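**Plan**

- Locants follow prostaglandin numbering. The retrosynthesis first cuts the C5=C6 Z-alkene (Wittig on a lactol) and reads the ring β-ketol C9(OH)–C10H2–C11(=O) as the oxa-Michael adduct of a cyclopent-2-enone (C9=C10–C11=O) with a C6 carboxyl on the C8 side chain, i.e. a cis-fused γ-lactone.
- The enone ring is then cut at C10–C11 and C8–C12. C8–C9=C10 is an allyl unit and C11(=O)–C12 an acyl unit, joined beforehand through an ester oxygen between C11 and C10, with a silyl group on C10.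
- Forward: enal 3 → α-silyl allylic alcohol 4 → ester 9 → one-flask [3,3] shift (C8–C12) and vinylsilane-terminated acylation (C10–C11) to cyclopentenone 13 → oxidation and lactonisation to bicyclic keto lactone 15 → ketals, lactol, Wittig α-chain → deketalisation.
- Stereochemistry: the C10 carbinol comes from a copper-catalysed enantioselective silyl addition and is relayed to C8 through the chair [3,3] transition state. C9 follows from the cis ring fusion of the lactonisation, C12 from equilibration next to the C11 ketone (trans to C8), and the Z-alkene from the salt-free Wittig reaction.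
- Helpers removed on the way: the ester oxygen link (it ends as the C11 carbonyl oxygen), the C10 silyl group, the C6 lactone and two dioxolanes.

Key step: step 5

Remark (assumption): the C15 carbinol configuration of building block 5 is immaterial because C15 is oxidised in step 6; the (R)-lactone is written so that every intermediate is a single stereoisomer.

**Route**

Step 1
Reactants: 1 3-[(tert-butyldimethylsilyl)oxy]propanal; 2 (triphenyl-λ5-phosphanylidene)acetaldehyde
Product: 3 (2E)-5-[(tert-butyldimethylsilyl)oxy]pent-2-enal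
Conditions: PhMe, 80 °C
Reagents that add atoms: none
Why: Wittig olefination with the formyl-stabilised ylide should give the E-enal that carries C6–C10 (aldehyde carbon = C10).

Step 2
Reactants: 3 (2E)-5-[(tert-butyldimethylsilyl)oxy]pent-2-enal
Product: 4 (1R,2E)-5-[(tert-butyldimethylsilyl)oxy]-1-[dimethyl(phenyl)silyl]pent-2-en-1-ol
Conditions: CuF(PPh3)3·2MeOH (cat.), DTBM-SEGPHOS (cat., the enantiomer that gives the 1R carbinol), PhMe2Si–Bpin, PhMe, 0 °C
Reagents that add atoms: (dimethylphenylsilyl)boronic acid pinacol ester, C[Si](C)(c1ccccc1)B1OC(C)(C)C(C)(C)O1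
Why: copper-catalysed enantioselective 1,2-addition of a silyl nucleophile to the aldehyde, in which the chiral bisphosphine selects the carbonyl face and so sets C10 (R), the centre that later relays to C8.

Step 3
Reactants: 5 (6R)-6-pentyloxan-2-one ((R)-δ-decalactone)
Product: 8 (5R)-5-[(tert-butyldimethylsilyl)oxy]decanoic acid, via potassium hydroxy-carboxylate 6 (not isolated), via silyl ester silyl ether 7 (not isolated)
Conditions: KOH, MeOH/H2O, 23 °C; evaporate; TBSCl, imidazole, DMF, 23 °C; AcOH/H2O/THF, 23 °C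
Reagents that add atoms: potassium hydroxide, [K+].[OH-]; tert-butyldimethylsilyl chloride, CC(C)(C)[Si](C)(C)Cl
Why: saponification, exhaustive silylation and selective hydrolysis of the labile silyl ester should give the O-protected C11–C20 acid without relactonisation and without touching the stereocentre.

Step 4
Reactants: 4 (1R,2E)-5-[(tert-butyldimethylsilyl)oxy]-1-[dimethyl(phenyl)silyl]pent-2-en-1-ol; 8 (5R)-5-[(tert-butyldimethylsilyl)oxy]decanoic acid
Product: 9 (1R,2E)-5-[(tert-butyldimethylsilyl)oxy]-1-[dimethyl(phenyl)silyl]pent-2-en-1-yl (5R)-5-[(tert-butyldimethylsilyl)oxy]decanoate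
Conditions: DCC, DMAP (cat.), CH2Cl2, 0 → 23 °C
Reagents that add atoms: none
Why: Steglich esterification under neutral conditions (no alkoxide, hence no Brook rearrangement of the α-silyl carbinol) links C11 to C10 through oxygen and leaves the C10 centre untouched.

Step 5
Reactants: 9 (1R,2E)-5-[(tert-butyldimethylsilyl)oxy]-1-[dimethyl(phenyl)silyl]pent-2-en-1-yl (5R)-5-[(tert-butyldimethylsilyl)oxy]decanoate
Product: 13 (4S,5R)-4-{2-[(tert-butyldimethylsilyl)oxy]ethyl}-5-{(3R)-3-[(tert-butyldimethylsilyl)oxy]octyl}cyclopent-2-en-1-one, via silyl ketene acetal 10 (not isolated), via trimethylsilyl ester 11 (not isolated), via acid chloride 12 (not isolated)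
Conditions: LiN(iPr)2, Me3SiCl, THF, −78 → 40 °C; volatiles removed in vacuo; (COCl)2, DMF (cat.), CH2Cl2, 0 °C; SnCl4, −78 → 0 °C
Reagents that add atoms: none
Why: LiN(iPr)2/Me3SiCl converts the ester into silyl ketene acetal 10, which undergoes the Ireland–Claisen [3,3]-sigmatropic shift through a chair transition state with the PhMe2Si group pseudo-equatorial, forming C8–C12, cleaving the O–C10 link and giving the (E)-vinylsilane 11; in the same flask the silyl ester is exchanged for acid chloride 12, whose SnCl4-derived acylium ion is attacked by the vinylsilane at the silicon-bearing carbon C10 (β-silyl cation at C9) and then loses the silyl group to leave the C9=C10–C11=O enone. The closest known reaction types are the Ireland–Claisen rearrangement of α-silylallyl esters and the vinylsilane-terminated intramolecular Friedel–Crafts acylation that gives cyclopent-2-enones. The five-membered ring closes in the 5-endo-trig mode at the vinylsilane. C8 is set by 1,3-chirality transfer from the (R)-C10 carbinol, which in this chair gives the C8 configuration of the target; C12 is formed without control and is written trans, the epimer expected after equilibration next to the ketone, and either epimer converges in step 6. The step needs ipso attack at C10 rather than C9, which the β-silicon stabilisation of the C9 cation secures, and enolisation only at C12, which is secured because all other oxygen functions are non-enolisable silyl ethers.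

Step 6
Reactants: 13 (4S,5R)-4-{2-[(tert-butyldimethylsilyl)oxy]ethyl}-5-{(3R)-3-[(tert-butyldimethylsilyl)oxy]octyl}cyclopent-2-en-1-one
Product: 15 (3aR,4R,6aS)-4-(3-oxooctyl)tetrahydro-2H-cyclopenta[b]furan-2,5(3H)-dione, via enone acid 14 (not isolated)
Conditions: CrO3, H2SO4, H2O, acetone, 0 → 23 °C; then camphorsulfonic acid (cat.), CH2Cl2, 23 °C
Reagents that add atoms: water, O
Why: Jones oxidation should cleave both silyl ethers and take C6 to the acid and C15 to the ketone, after which the acid-catalysed intramolecular oxa-Michael addition of the C6 carboxyl to C9 can close only cis-fused, setting C9 with its oxygen cis to C7, while C12 settles in the exo (trans) position.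

Step 7
Reactants: 15 (3aR,4R,6aS)-4-(3-oxooctyl)tetrahydro-2H-cyclopenta[b]furan-2,5(3H)-dione
Product: 16 (3aR,4R,6aS)-5,5-(ethylenedioxy)-4-[2-(2-pentyl-1,3-dioxolan-2-yl)ethyl]hexahydro-2H-cyclopenta[b]furan-2-one
Conditions: (Me3SiOCH2)2, Me3SiOTf (cat.), CH2Cl2, −78 → −20 °C
Reagents that add atoms: 1,2-bis(trimethylsilyloxy)ethane, C[Si](C)(C)OCCO[Si](C)(C)C
Why: silyl-triflate-catalysed ketalisation at low temperature should mask the C11 and C15 ketones before the hydride and ylide steps without β-elimination of the lactone oxygen.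

Step 8
Reactants: 16 (3aR,4R,6aS)-5,5-(ethylenedioxy)-4-[2-(2-pentyl-1,3-dioxolan-2-yl)ethyl]hexahydro-2H-cyclopenta[b]furan-2-one
Product: 17 (2RS,3aR,4R,6aS)-5,5-(ethylenedioxy)-4-[2-(2-pentyl-1,3-dioxolan-2-yl)ethyl]hexahydro-2H-cyclopenta[b]furan-2-ol (lactol, both anomers)
Conditions: iBu2AlH, PhMe, −78 °C
Reagents that add atoms: none
Why: half-reduction of the γ-lactone to the lactol with iBu2AlH at low temperature, to which the ketals are inert.

Step 9
Reactants: 17 (2RS,3aR,4R,6aS)-5,5-(ethylenedioxy)-4-[2-(2-pentyl-1,3-dioxolan-2-yl)ethyl]hexahydro-2H-cyclopenta[b]furan-2-ol; 18 (4-carboxybutyl)triphenylphosphonium bromide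
Product: 20 (5Z)-7-{(6R,7R,8S)-8-hydroxy-6-[2-(2-pentyl-1,3-dioxolan-2-yl)ethyl]-1,4-dioxaspiro[4.4]nonan-7-yl}hept-5-enoic acid, via phosphorus ylide 19 (not isolated)
Conditions: KOtBu, THF, 0 → 23 °C
Reagents that add atoms: none
Why: Wittig olefination of the lactol with the non-stabilised ylide under salt-free potassium conditions should give the C5=C6 Z-alkene and release the 9-hydroxyl, with no enolisable ketone present.

Step 10
Reactants: 20 (5Z)-7-{(6R,7R,8S)-8-hydroxy-6-[2-(2-pentyl-1,3-dioxolan-2-yl)ethyl]-1,4-dioxaspiro[4.4]nonan-7-yl}hept-5-enoic acid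
Product: 21 13,14-dihydro-15-keto-PGD2, (5Z)-7-[(1R,2R,5S)-5-hydroxy-3-oxo-2-(3-oxooctyl)cyclopentyl]hept-5-enoic acid
Conditions: AcOH/H2O/THF (3:1:1), 40 °C
Reagents that add atoms: water, O
Why: mild acid hydrolysis of both dioxolanes should unveil the C11 and C15 ketones while C12 stays in the thermodynamically favoured trans arrangement.

**Compound list**

1 | 3-[(tert-butyldimethylsilyl)oxy]propanal | O=CCCO[Si](C)(C)C(C)(C)C | starting material
2 | (triphenyl-λ5-phosphanylidene)acetaldehyde | O=CC=P(c1ccccc1)(c1ccccc1)c1ccccc1 | starting material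
3 | (2E)-5-[(tert-butyldimethylsilyl)oxy]pent-2-enal | O=C/C=C/CCO[Si](C)(C)C(C)(C)C | intermediate
4 | (1R,2E)-5-[(tert-butyldimethylsilyl)oxy]-1-[dimethyl(phenyl)silyl]pent-2-en-1-ol | O[C@H]([Si](C)(C)c1ccccc1)/C=C/CCO[Si](C)(C)C(C)(C)C | intermediate
5 | (6R)-6-pentyloxan-2-one ((R)-δ-decalactone) | CCCCC[C@@H]1CCCC(=O)O1 | starting material
6 | potassium (5R)-5-hydroxydecanoate | CCCCC[C@@H](O)CCCC(=O)[O-].[K+] | intermediate
7 | tert-butyldimethylsilyl (5R)-5-[(tert-butyldimethylsilyl)oxy]decanoate | CCCCC[C@@H](O[Si](C)(C)C(C)(C)C)CCCC(=O)O[Si](C)(C)C(C)(C)C | intermediate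
8 | (5R)-5-[(tert-butyldimethylsilyl)oxy]decanoic acid | CCCCC[C@@H](O[Si](C)(C)C(C)(C)C)CCCC(=O)O | intermediate
9 | (1R,2E)-5-[(tert-butyldimethylsilyl)oxy]-1-[dimethyl(phenyl)silyl]pent-2-en-1-yl (5R)-5-[(tert-butyldimethylsilyl)oxy]decanoate | CCCCC[C@@H](O[Si](C)(C)C(C)(C)C)CCCC(=O)O[C@H]([Si](C)(C)c1ccccc1)/C=C/CCO[Si](C)(C)C(C)(C)C | intermediate
10 | O-trimethylsilyl ketene acetal of ester 9 (C11=C12 enol double bond, geometry not decisive; C10 R) | CCCCC[C@@H](O[Si](C)(C)C(C)(C)C)CCC=C(O[Si](C)(C)C)O[C@H]([Si](C)(C)c1ccccc1)/C=C/CCO[Si](C)(C)C(C)(C)C | intermediate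
11 | trimethylsilyl (2RS,3R,4E)-3-{2-[(tert-butyldimethylsilyl)oxy]ethyl}-2-{(3R)-3-[(tert-butyldimethylsilyl)oxy]octyl}-5-[dimethyl(phenyl)silyl]pent-4-enoate | CCCCC[C@@H](O[Si](C)(C)C(C)(C)C)CCC(C(=O)O[Si](C)(C)C)[C@@H](CCO[Si](C)(C)C(C)(C)C)/C=C/[Si](C)(C)c1ccccc1 | intermediate
12 | (2RS,3S,4E)-3-{2-[(tert-butyldimethylsilyl)oxy]ethyl}-2-{(3R)-3-[(tert-butyldimethylsilyl)oxy]octyl}-5-[dimethyl(phenyl)silyl]pent-4-enoyl chloride (same spatial arrangement at C3 as in 11; the descriptor changes because of Cl) | CCCCC[C@@H](O[Si](C)(C)C(C)(C)C)CCC(C(=O)Cl)[C@@H](CCO[Si](C)(C)C(C)(C)C)/C=C/[Si](C)(C)c1ccccc1 | intermediate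
13 | (4S,5R)-4-{2-[(tert-butyldimethylsilyl)oxy]ethyl}-5-{(3R)-3-[(tert-butyldimethylsilyl)oxy]octyl}cyclopent-2-en-1-one | O=C1C=C[C@H](CCO[Si](C)(C)C(C)(C)C)[C@H]1CC[C@@H](CCCCC)O[Si](C)(C)C(C)(C)C | intermediate
14 | [(1S,5R)-4-oxo-5-(3-oxooctyl)cyclopent-2-en-1-yl]acetic acid | O=C1C=C[C@H](CC(=O)O)[C@H]1CCC(=O)CCCCC | intermediate
15 | (3aR,4R,6aS)-4-(3-oxooctyl)tetrahydro-2H-cyclopenta[b]furan-2,5(3H)-dione | O=C1C[C@@H]2OC(=O)C[C@@H]2[C@H]1CCC(=O)CCCCC | intermediate
16 | (3aR,4R,6aS)-5,5-(ethylenedioxy)-4-[2-(2-pentyl-1,3-dioxolan-2-yl)ethyl]hexahydro-2H-cyclopenta[b]furan-2-one | O1CCOC12C[C@@H]3OC(=O)C[C@@H]3[C@H]2CCC2(CCCCC)OCCO2 | intermediate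
17 | (2RS,3aR,4R,6aS)-5,5-(ethylenedioxy)-4-[2-(2-pentyl-1,3-dioxolan-2-yl)ethyl]hexahydro-2H-cyclopenta[b]furan-2-ol | O1CCOC12C[C@@H]3OC(O)C[C@@H]3[C@H]2CCC2(CCCCC)OCCO2 | intermediate
18 | (4-carboxybutyl)triphenylphosphonium bromide | OC(=O)CCCC[P+](c1ccccc1)(c1ccccc1)c1ccccc1.[Br-] | starting material
19 | potassium 5-(triphenyl-λ5-phosphanylidene)pentanoate | [K+].[O-]C(=O)CCCC=P(c1ccccc1)(c1ccccc1)c1ccccc1 | intermediate
20 | (5Z)-7-{(6R,7R,8S)-8-hydroxy-6-[2-(2-pentyl-1,3-dioxolan-2-yl)ethyl]-1,4-dioxaspiro[4.4]nonan-7-yl}hept-5-enoic acid | CCCCCC2(OCCO2)CC[C@H]1C3(OCCO3)C[C@H](O)[C@@H]1C/C=C\CCCC(=O)O | intermediate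
21 | 13,14-dihydro-15-keto-PGD2, (5Z)-7-[(1R,2R,5S)-5-hydroxy-3-oxo-2-(3-oxooctyl)cyclopentyl]hept-5-enoic acid | CCCCCC(=O)CC[C@H]1C(=O)C[C@H](O)[C@@H]1C/C=C\CCCC(=O)O | target

**Count and risks**

Total step count: 10. Longest linear sequence: 9 steps (1 → 3 → 4 → 9 → 13 → 15 → 16 → 17 → 20 → 21).

Step 5 is the most likely to fail. The vinylsilane may be protodesilylated, or the β-silyl cation may be captured by the C6 silyl ether oxygen before ring closure. The α-branched acid chloride may also form a ketene and oligomerise. The fallback closes the ring by metathesis instead of acylation; it sets out from 9 and returns at 13. The Ireland–Claisen rearrangement is run alone with aqueous work-up to give (2RS,3R,4E)-3-{2-[(tert-butyldimethylsilyl)oxy]ethyl}-2-{(3R)-3-[(tert-butyldimethylsilyl)oxy]octyl}-5-[dimethyl(phenyl)silyl]pent-4-enoic acid F1. Coupling with N,O-dimethylhydroxylamine (EDC) gives the N-methoxy-N-methylamide F2. Vinylmagnesium bromide converts it into the vinyl ketone (4RS,5R,6E)-5-{2-[(tert-butyldimethylsilyl)oxy]ethyl}-4-{(3R)-3-[(tert-butyldimethylsilyl)oxy]octyl}-7-[dimethyl(phenyl)silyl]hepta-1,6-dien-3-one F3. Ring-closing metathesis (second-generation Hoveyda–Grubbs catalyst, PhMe, 80 °C) between the vinyl ketone and the silyl-substituted C9 alkene then gives 13; here the ring CH next to the carbonyl comes from the vinyl Grignard reagent.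

Step 2 is the second risk. The silyl group may be transferred to the β-carbon of the enal (conjugate addition), the copper alkoxide may undergo Brook rearrangement, or the face selectivity may be poor. The fallback uses stoichiometric asymmetric reduction of an acylsilane; it sets out from 3 and returns at 4. PhMe2SiLi (THF, −78 °C) adds 1,2 to 3 to give racemic (1RS,2E)-5-[(tert-butyldimethylsilyl)oxy]-1-[dimethyl(phenyl)silyl]pent-2-en-1-ol F4. Swern oxidation gives the acylsilane (2E)-5-[(tert-butyldimethylsilyl)oxy]-1-[dimethyl(phenyl)silyl]pent-2-en-1-one F5. Reduction with B-chlorodiisopinocampheylborane (the enantiomer that gives the R carbinol) gives 4.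

Step 10 is the third risk. Acid may dehydrate the C9 β-ketol to the C9=C10 enone, and the hindered C11 dioxolane may cleave incompletely. The fallback installs the ketones last by oxidation instead of unmasking them with acid; it sets out from 15 and returns at 21.
- NaBH4/CeCl3 reduces both ketones to (3aR,4R,6aS)-5-hydroxy-4-(3-hydroxyoctyl)hexahydro-2H-cyclopenta[b]furan-2-one F6 (C11 and C15 epimers are immaterial).
- TBSCl/imidazole gives the bis(tert-butyldimethylsilyl) ether F7.
- iBu2AlH gives the lactol F8.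
- The Wittig reaction of step 9 gives (5Z)-11,15-bis[(tert-butyldimethylsilyl)oxy]-9α-hydroxyprost-5-enoic acid F9.
- Dihydropyran/pyridinium p-toluenesulfonate gives the 9-O-tetrahydropyranyl ether tetrahydropyranyl ester F10.
- Bu4NF removes both silyl groups to give the 11,15-diol F11.
- Swern oxidation gives the 11,15-diketone F12.
- AcOH/H2O/THF at 23–35 °C removes the tetrahydropyranyl groups, under milder conditions than dioxolane hydrolysis, to give 21.

Further compounds

F1 | step 5 | (2RS,3R,4E)-3-{2-[(tert-butyldimethylsilyl)oxy]ethyl}-2-{(3R)-3-[(tert-butyldimethylsilyl)oxy]octyl}-5-[dimethyl(phenyl)silyl]pent-4-enoic acid | CCCCC[C@@H](O[Si](C)(C)C(C)(C)C)CCC(C(=O)O)[C@@H](CCO[Si](C)(C)C(C)(C)C)/C=C/[Si](C)(C)c1ccccc1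
F2 | step 5 | (2RS,3R,4E)-3-{2-[(tert-butyldimethylsilyl)oxy]ethyl}-2-{(3R)-3-[(tert-butyldimethylsilyl)oxy]octyl}-5-[dimethyl(phenyl)silyl]-N-methoxy-N-methylpent-4-enamide | CCCCC[C@@H](O[Si](C)(C)C(C)(C)C)CCC(C(=O)N(C)OC)[C@@H](CCO[Si](C)(C)C(C)(C)C)/C=C/[Si](C)(C)c1ccccc1
F3 | step 5 | (4RS,5R,6E)-5-{2-[(tert-butyldimethylsilyl)oxy]ethyl}-4-{(3R)-3-[(tert-butyldimethylsilyl)oxy]octyl}-7-[dimethyl(phenyl)silyl]hepta-1,6-dien-3-one | CCCCC[C@@H](O[Si](C)(C)C(C)(C)C)CCC(C(=O)C=C)[C@@H](CCO[Si](C)(C)C(C)(C)C)/C=C/[Si](C)(C)c1ccccc1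
F4 | step 2 | (1RS,2E)-5-[(tert-butyldimethylsilyl)oxy]-1-[dimethyl(phenyl)silyl]pent-2-en-1-ol | OC([Si](C)(C)c1ccccc1)/C=C/CCO[Si](C)(C)C(C)(C)C
F5 | step 2 | (2E)-5-[(tert-butyldimethylsilyl)oxy]-1-[dimethyl(phenyl)silyl]pent-2-en-1-one | O=C([Si](C)(C)c1ccccc1)/C=C/CCO[Si](C)(C)C(C)(C)C
F6 | step 10 | (3aR,4R,6aS)-5-hydroxy-4-(3-hydroxyoctyl)hexahydro-2H-cyclopenta[b]furan-2-one (C5 and side-chain carbinol epimers) | OC1C[C@@H]2OC(=O)C[C@@H]2[C@H]1CCC(O)CCCCC
F7 | step 10 | (3aR,4R,6aS)-5-[(tert-butyldimethylsilyl)oxy]-4-{3-[(tert-butyldimethylsilyl)oxy]octyl}hexahydro-2H-cyclopenta[b]furan-2-one | CC(C)(C)[Si](C)(C)OC1C[C@@H]2OC(=O)C[C@@H]2[C@H]1CCC(CCCCC)O[Si](C)(C)C(C)(C)C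
F8 | step 10 | (3aR,4R,6aS)-5-[(tert-butyldimethylsilyl)oxy]-4-{3-[(tert-butyldimethylsilyl)oxy]octyl}hexahydro-2H-cyclopenta[b]furan-2-ol | CC(C)(C)[Si](C)(C)OC1C[C@@H]2OC(O)C[C@@H]2[C@H]1CCC(CCCCC)O[Si](C)(C)C(C)(C)C
F9 | step 10 | (5Z)-11,15-bis[(tert-butyldimethylsilyl)oxy]-9α-hydroxyprost-5-enoic acid | CCCCCC(O[Si](C)(C)C(C)(C)C)CC[C@H]1C(O[Si](C)(C)C(C)(C)C)C[C@H](O)[C@@H]1C/C=C\CCCC(=O)O
F10 | step 10 | tetrahydropyran-2-yl (5Z)-11,15-bis[(tert-butyldimethylsilyl)oxy]-9α-(tetrahydropyran-2-yloxy)prost-5-enoate | CCCCCC(O[Si](C)(C)C(C)(C)C)CC[C@H]1C(O[Si](C)(C)C(C)(C)C)C[C@H](OC2CCCCO2)[C@@H]1C/C=C\CCCC(=O)OC1CCCCO1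
F11 | step 10 | tetrahydropyran-2-yl (5Z)-11,15-dihydroxy-9α-(tetrahydropyran-2-yloxy)prost-5-enoate | CCCCCC(O)CC[C@H]1C(O)C[C@H](OC2CCCCO2)[C@@H]1C/C=C\CCCC(=O)OC1CCCCO1
F12 | step 10 | tetrahydropyran-2-yl (5Z)-11,15-dioxo-9α-(tetrahydropyran-2-yloxy)prost-5-enoate | CCCCCC(=O)CC[C@H]1C(=O)C[C@H](OC2CCCCO2)[C@@H]1C/C=C\CCCC(=O)OC1CCCCO1
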